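**Retrosynthetic overview**
1. Key C–C disconnection, C8–C9 of the acyl chain: octadecanal 1, used as its N–H hydrazone, acts as a C18 alkyl-carbanion equivalent (the electrophilic CHO carbon is made nucleophilic). It is joined to the electrophilic CH2Br carbon of ethyl 8-bromooctanoate 2 with loss of N2, through hydrazone 3, to give ethyl hexacosanoate 4.
2. Ester C–O disconnection: 4 and tyrosol 5 give target 6 by lipase transesterification at the primary alcohol only, so the phenol is never protected.
3. No ring is formed; the benzene ring is bought in.

Assumption: the target has no stereocentre and no stereogenic double bond, so the single-enantiomer requirement is met by the achiral compound itself.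

**Step 1**
Reactants: 1 octadecanal; 2 ethyl 8-bromooctanoate
Product: 4 ethyl hexacosanoate, via octadecanal hydrazone 3 (not isolated)
Conditions: N2H4·H2O (1.2 equiv to 1), THF, 4 Å MS, rt, 1 h; then 2 (limiting, 1 used at 1.5 equiv), Ni(cod)2 (10 mol %), PMe3 (20 mol %), K3PO4 (2 equiv), THF, 60 °C, 16 h
Reagents that add atoms: none
Why: Proposed new method: hydrazone 3 is a Wolff–Kishner-type alkyl-carbanion equivalent, so the normally electrophilic CHO carbon of 1 becomes the nucleophile toward the electrophilic CH2Br carbon of 2; electron-rich zerovalent nickel (Ni(cod)2/PMe3) activates the primary C–Br bond by halogen abstraction and radical rebound, K3PO4 deprotonates the nickel-bound hydrazone to a diazenide, loss of N2 leaves a dialkylnickel that closes C8–C9 by C(sp3)–C(sp3) reductive elimination, and the remote ethyl ester is inert to K3PO4 at 60 °C; the closest known reaction type is the nickel-catalysed denitrogenative cross-coupling of aryl-aldehyde N–H hydrazones with aryl and unactivated alkyl halides (carbonyl umpolung), and the extension here is to a fully aliphatic hydrazone; no stereocentre is formed.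

**Step 2**
Reactants: 4 ethyl hexacosanoate; 5 tyrosol
Product: 6 2-(4-hydroxyphenyl)ethyl hexacosanoate
Conditions: Novozym 435 (immobilised Candida antarctica lipase B, 20 wt %), 5 in threefold excess, toluene/2-methyl-2-butanol 4:1, 5 Å MS, 65 °C, 48 h
Reagents that add atoms: none
Why: In this lipase-catalysed transesterification the acyl-enzyme formed from 4 passes the hexacosanoyl group only to the unhindered primary aliphatic hydroxyl of 5, the phenolic hydroxyl is not acylated by this enzyme, and trapping ethanol on the sieves drives the equilibrium; no stereocentre is involved.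

**Compound list**
1 | octadecanal (stearaldehyde) | CCCCCCCCCCCCCCCCCC=O | starting material
2 | ethyl 8-bromooctanoate | CCOC(=O)CCCCCCCBr | starting material
3 | (E)-octadecanal hydrazone, (E)-octadecylidenehydrazine | CCCCCCCCCCCCCCCCC/C=N/N | intermediate
4 | ethyl hexacosanoate | CCCCCCCCCCCCCCCCCCCCCCCCCC(=O)OCC | intermediate
5 | tyrosol, 4-(2-hydroxyethyl)phenol | OCCc1ccc(O)cc1 | starting material
6 | 2-(4-hydroxyphenyl)ethyl hexacosanoate | CCCCCCCCCCCCCCCCCCCCCCCCCC(=O)OCCc1ccc(O)cc1 | target

**Total step count:** 2
**Longest linear sequence:** 2

**Steps most likely to fail**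
The route has only two steps, so both are ranked, and step 1 is ranked once for each of its two stages.

1. Step 1, nickel coupling stage. The risks are N-alkylation of 3 by 2, plain Wolff–Kishner reduction of 3 to octadecane, and β-hydride loss from the alkylnickel. The fallback keeps the aldehyde carbon as the nucleophile but makes the chemistry stoichiometric and radical-terminated. It sets out from 1 and comes back to the route at 4. Compound 1 is condensed with tritylhydrazine (EtOH, rt) to the stable (E)-octadecanal N-tritylhydrazone F1. LiN(iPr)2 (1.0 equiv, THF, −78 °C) gives its delocalised azo anion, which 2 alkylates at carbon (−78 °C to 0 °C) to give racemic ethyl 9-(trityldiazenyl)hexacosanoate F2. Warmed to rt with EtSH, this azo compound fragments to N2, the trityl radical and the C9 radical, which takes hydrogen from the thiol and gives 4; the transient C9 stereocentre disappears.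

2. Step 1, hydrazone stage. The risks are azine formation from 1, hydrazine carried over to the nickel catalyst, and hydrazinolysis of the ester of 2. The fallback gives up the hydrazone and builds the same C8–C9 bond by olefination and hydrogenation. It sets out from 2, uses 1 as the aldehyde partner, and comes back at 4. Compound 2 and PPh3 (MeCN, reflux) give (8-ethoxy-8-oxooctyl)triphenylphosphonium bromide F3. Its ylide (NaN(SiMe3)2, THF, −78 °C) reacts with 1 in a Wittig reaction to give ethyl (Z)-hexacos-8-enoate F4. Hydrogenation (H2 1 atm, Pd/C, EtOAc, rt) gives 4.

3. Step 2. The risk is slow enzymatic turnover with the poorly soluble C26 ester. The fallback replaces the enzyme by a chemical esterification. It sets out from 4 and comes back at 6. Saponification (LiOH, THF/EtOH/H2O, 60 °C, then HCl) gives hexacosanoic acid F5. Mitsunobu esterification with 5 (PPh3, DIAD, THF, 0 °C to 40 °C) then forms 6, because the carboxylic acid (pKa about 5) is the pronucleophile and the phenol (pKa about 10) is neither activated nor competitive.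

**Further compounds**
F1 | step 1 | (E)-octadecanal N-tritylhydrazone | CCCCCCCCCCCCCCCCC/C=N/NC(c1ccccc1)(c1ccccc1)c1ccccc1
F2 | step 1 | ethyl 9-[(E)-trityldiazenyl]hexacosanoate (racemate) | CCCCCCCCCCCCCCCCCC(CCCCCCCC(=O)OCC)/N=N/C(c1ccccc1)(c1ccccc1)c1ccccc1
F3 | step 1 | (8-ethoxy-8-oxooctyl)triphenylphosphonium bromide | CCOC(=O)CCCCCCC[P+](c1ccccc1)(c1ccccc1)c1ccccc1.[Br-]
F4 | step 1 | ethyl (Z)-hexacos-8-enoate | CCCCCCCCCCCCCCCCC/C=C\CCCCCCC(=O)OCC
F5 | step 2 | hexacosanoic acid | CCCCCCCCCCCCCCCCCCCCCCCCCC(=O)O
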